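**Remark on the chemistry:** the single stereocentre is (R) (OH > C(=O)Ar > CH2Ar > H). It is bought with methyl (R)-glycidate and no bond to it is made or broken afterwards. Ring A is the 2,4-dihydroxy-3-prenylphenyl ring, with C1′ the carbon bonded to the ketone.

**Retrosynthetic overview**
1. Target 18 comes from 17 by one acidic methanolysis (two aryl MOM acetals, one TBS ether).
2. The C(=O)–C1′ bond is cut. C1′ is the 2-methyl carbon of 2-methyl-3-prenyl-4-pyranone 13, which is joined to ester 10 by a lateral Claisen condensation; the pyranone ring is then transposed into ring A in the same flask.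
3. Enabling feature: ring A is a 4-acyl-2-alkylresorcinol, the enol form of a cyclised 1,3,5-tricarbonyl chain. Its O–C2′–C3′(prenyl)–C4′–O–C5′–C6′ array maps atom for atom onto O1–C2–C3(prenyl)–C4(=O)–C5–C6 of a 4-pyranone, and C1′, flanked by the ketone and C2′–O, is a latent doubly activated carbanion.
4. Ester 10 comes from aryl bromide 6 by copper-catalysed Grignard opening of methyl (R)-glycidate 7. Bromide 6 comes from 3,5-dibromosalicylaldehyde 1 (Dakin oxidation, MOM protection, ortho-selective Br/Li exchange, prenylation). Pyranone 13 comes from maltol 11 (triflate, Stille prenylation).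
5. Ring order: ring B and the pyranone ring are bought intact; ring A is the only ring formed, last, in step 8, from the pyranone ring.

Key step: step 8

**Step 1**
Reactants: 1 3,5-dibromo-2-hydroxybenzaldehyde
Product: 3 3,5-dibromobenzene-1,2-diol, via 3,5-dibromo-2-hydroxyphenyl formate 2 (not isolated)
Conditions: H2O2 (30% aq), NaOH, H2O/THF, 0 °C → rt; then aq HCl
Reagents that add atoms: hydrogen peroxide, OO
Why: Dakin oxidation, in which hydroperoxide adds to the ortho-hydroxybenzaldehyde, the aryl group migrates to oxygen and formate 2 is saponified in situ, so the formyl carbon is exchanged for the second catechol oxygen while both bromides stay in place.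

**Step 2**
Reactants: 3 3,5-dibromobenzene-1,2-diol
Product: 4 1,5-dibromo-2,3-bis(methoxymethoxy)benzene
Conditions: MOMCl, i-Pr2NEt, CH2Cl2, 0 °C → rt
Reagents that add atoms: chloromethyl methyl ether, COCCl
Why: Williamson-type O-alkylation of both phenols with the reactive α-chloro ether should give the bis-MOM acetal, which tolerates organolithium, Grignard and alkoxide reagents and later directs the halogen–metal exchange.

**Step 3**
Reactants: 4 1,5-dibromo-2,3-bis(methoxymethoxy)benzene
Product: 6 5-bromo-1,2-bis(methoxymethoxy)-3-(3-methylbut-2-en-1-yl)benzene, via [5-bromo-2,3-bis(methoxymethoxy)phenyl]lithium 5 (not isolated)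
Conditions: n-BuLi (1.05 equiv), THF, −78 °C; CuI (cat.), prenyl bromide, −78 → 0 °C
Reagents that add atoms: 1-bromo-3-methylbut-2-ene, CC(C)=CCBr
Why: Bromine–lithium exchange should be fastest at the bromide ortho to the coordinating OMOM group (the behaviour of 2,4-dibromoanisole), and copper-catalysed SN2 allylation of the aryl metal at the primary carbon of prenyl bromide should give the linear prenyl arene.

**Step 4**
Reactants: 6 5-bromo-1,2-bis(methoxymethoxy)-3-(3-methylbut-2-en-1-yl)benzene; 7 methyl (2R)-oxirane-2-carboxylate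
Product: 9 methyl (2R)-3-[3,4-bis(methoxymethoxy)-5-(3-methylbut-2-en-1-yl)phenyl]-2-hydroxypropanoate, via arylmagnesium bromide 8 (not isolated)
Conditions: Mg, THF, 45 °C; CuI (cat.), 7, −40 → −20 °C; aq NH4Cl
Reagents that add atoms: none
Why: Copper-catalysed Grignard opening of a glycidic ester should occur at the unsubstituted C3 faster than addition to the ester at low temperature, and because the C2–O bond of 7 is not touched the (R) configuration carries over unchanged.

**Step 5**
Reactants: 9 methyl (2R)-3-[3,4-bis(methoxymethoxy)-5-(3-methylbut-2-en-1-yl)phenyl]-2-hydroxypropanoate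
Product: 10 methyl (2R)-3-[3,4-bis(methoxymethoxy)-5-(3-methylbut-2-en-1-yl)phenyl]-2-[(tert-butyldimethylsilyl)oxy]propanoate
Conditions: TBSCl, imidazole, DMF, rt
Reagents that add atoms: tert-butyldimethylsilyl chloride, CC(C)(C)[Si](C)(C)Cl
Why: Standard imidazole-promoted silylation of a secondary alcohol should mask the α-hydroxyl, so that the ester carbonyl is the only electrophilic site offered in step 8 and the stereocentre is not involved.

**Step 6**
Reactants: 11 3-hydroxy-2-methyl-4H-pyran-4-one (maltol)
Product: 12 2-methyl-4-oxo-4H-pyran-3-yl trifluoromethanesulfonate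
Conditions: Tf2O, pyridine, CH2Cl2, 0 °C
Reagents that add atoms: trifluoromethanesulfonic anhydride, O=S(=O)(OS(=O)(=O)C(F)(F)F)C(F)(F)F
Why: O-sulfonylation of the enolic 3-hydroxyl of maltol should give an enol triflate that is a competent partner for oxidative addition to palladium(0).

**Step 7**
Reactants: 12 2-methyl-4-oxo-4H-pyran-3-yl trifluoromethanesulfonate
Product: 13 2-methyl-3-(3-methylbut-2-en-1-yl)-4H-pyran-4-one
Conditions: Bu3Sn(prenyl), Pd(PPh3)4 (cat.), LiCl, DMF, 80 °C
Reagents that add atoms: tributyl(3-methylbut-2-en-1-yl)stannane, CCCC[Sn](CCCC)(CCCC)CC=C(C)C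
Why: Stille cross-coupling of the enol triflate with the allylic stannane (chloride-promoted transmetalation) should transfer the prenyl group mainly through its primary carbon, which places the future C3′ substituent before ring A exists.

**Step 8**
Reactants: 13 2-methyl-3-(3-methylbut-2-en-1-yl)-4H-pyran-4-one; 10 methyl (2R)-3-[3,4-bis(methoxymethoxy)-5-(3-methylbut-2-en-1-yl)phenyl]-2-[(tert-butyldimethylsilyl)oxy]propanoate
Product: 17 (2R)-3-[3,4-bis(methoxymethoxy)-5-(3-methylbut-2-en-1-yl)phenyl]-2-[(tert-butyldimethylsilyl)oxy]-1-[2,4-dihydroxy-3-(3-methylbut-2-en-1-yl)phenyl]propan-1-one, via lithium dienolate 14 (not isolated), via 2-(acylmethyl)pyranone 15 (not isolated), via ring-opened methoxyenone triketone 16 (not isolated)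
Conditions: 13 (2.2 equiv), LiHMDS (2.1 equiv), THF, −78 °C; 10 (1 equiv), −78 → 0 °C; then MeOH, 50 °C; AcOH quench
Reagents that add atoms: none
Why: Proposed new method: LiHMDS removes a proton from the 2-methyl group of 13 (vinylogous γ-deprotonation), and the exocyclic carbon of dienolate 14 attacks the ester carbonyl of 10 in a Claisen condensation that forms the C(=O)–C1′ bond and leaves 15 as its enolate beside one equivalent of lithium methoxide (the second equivalent of 14 serves as base). In methanol this methoxide should add to the unsubstituted C6 of the pyranone, the C6–O1 bond should break by retro-oxa-Michael (E1cB) opening to the β-methoxyenone 16, the doubly activated C1′ methylene should close onto the methoxy-bearing carbon with loss of methoxide, and double enolisation of the resulting cyclohexenedione should give the resorcinol, so that the pyranone oxygen becomes the 2′-OH, the pyranone carbonyl becomes the 4′-OH and methoxide acts only as a shuttle. The closest known reaction types are the lateral Claisen acylation of 2-methyl-4-pyranones and 2-methylchromones with esters, and the base-induced conversion of 4-pyranones and open-chain polyketones into resorcinols by ring opening and intramolecular aldol condensation (2,6-dimethyl-4-pyranone to orcinol, 1-aryl-1,3,5,7-tetraketones to 2,4-dihydroxyaryl ketones); their merger in one flask on a 6-unsubstituted 3-alkylpyranone is the untested part. The one ring that closes is the six-membered carbocycle of ring A, by 6-endo-trig addition–elimination between C1′ and C6′ (equally describable as 6π-electrocyclisation of the trienolate followed by loss of methoxide), and the closure is irreversible because it ends in an arene. No stereocentre is created, and the existing (R) centre should survive because its ketone is already enolised towards C1′ in 15 and 16 (a 1,3-dicarbonyl enolate is not deprotonated again at the other α-carbon) and is a deactivated vinylogous carboxylate of a bis-phenoxide in 17. The step needs C- over O-acylation (O-acyl products revert under the methoxide present), attack of methoxide at C6 and not C2 (C2 is shielded and deactivated by the enolate side chain) and closure through carbon and not oxygen (O-closure only regenerates 15), while the substitution pattern of ring A cannot vary because every ring atom keeps the position it had in the pyranone.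

**Step 9**
Reactants: 17 (2R)-3-[3,4-bis(methoxymethoxy)-5-(3-methylbut-2-en-1-yl)phenyl]-2-[(tert-butyldimethylsilyl)oxy]-1-[2,4-dihydroxy-3-(3-methylbut-2-en-1-yl)phenyl]propan-1-one
Product: 18 (2R)-1-[2,4-dihydroxy-3-(3-methylbut-2-en-1-yl)phenyl]-3-[3,4-dihydroxy-5-(3-methylbut-2-en-1-yl)phenyl]-2-hydroxypropan-1-one
Conditions: HCl (aq, cat.), MeOH, rt → 40 °C
Reagents that add atoms: none
Why: Acid-catalysed methanolysis (acetal exchange and silyl ether solvolysis) should cleave the two aryl MOM groups and the secondary TBS ether in one operation under conditions commonly tolerated by ortho-prenylphenols, and the stereocentre is not enolised in dilute acid at this temperature.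

**Compound list**
1 | 3,5-dibromo-2-hydroxybenzaldehyde | O=Cc1cc(Br)cc(Br)c1O | starting material
2 | 3,5-dibromo-2-hydroxyphenyl formate | O=COc1cc(Br)cc(Br)c1O | intermediate
3 | 3,5-dibromobenzene-1,2-diol | Oc1cc(Br)cc(Br)c1O | intermediate
4 | 1,5-dibromo-2,3-bis(methoxymethoxy)benzene | COCOc1cc(Br)cc(Br)c1OCOC | intermediate
5 | [5-bromo-2,3-bis(methoxymethoxy)phenyl]lithium | [Li]c1cc(Br)cc(OCOC)c1OCOC | intermediate
6 | 5-bromo-1,2-bis(methoxymethoxy)-3-(3-methylbut-2-en-1-yl)benzene | CC(C)=CCc1cc(Br)cc(OCOC)c1OCOC | intermediate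
7 | methyl (2R)-oxirane-2-carboxylate (methyl (R)-glycidate) | COC(=O)[C@H]1CO1 | starting material
8 | [3,4-bis(methoxymethoxy)-5-(3-methylbut-2-en-1-yl)phenyl]magnesium bromide | CC(C)=CCc1cc([Mg]Br)cc(OCOC)c1OCOC | intermediate
9 | methyl (2R)-3-[3,4-bis(methoxymethoxy)-5-(3-methylbut-2-en-1-yl)phenyl]-2-hydroxypropanoate | COC(=O)[C@H](O)Cc1cc(CC=C(C)C)c(OCOC)c(OCOC)c1 | intermediate
10 | methyl (2R)-3-[3,4-bis(methoxymethoxy)-5-(3-methylbut-2-en-1-yl)phenyl]-2-[(tert-butyldimethylsilyl)oxy]propanoate | COC(=O)[C@H](O[Si](C)(C)C(C)(C)C)Cc1cc(CC=C(C)C)c(OCOC)c(OCOC)c1 | intermediate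
11 | 3-hydroxy-2-methyl-4H-pyran-4-one (maltol) | CC1=C(O)C(=O)C=CO1 | starting material
12 | 2-methyl-4-oxo-4H-pyran-3-yl trifluoromethanesulfonate | CC1=C(OS(=O)(=O)C(F)(F)F)C(=O)C=CO1 | intermediate
13 | 2-methyl-3-(3-methylbut-2-en-1-yl)-4H-pyran-4-one | CC1=C(CC=C(C)C)C(=O)C=CO1 | intermediate
14 | lithium 2-methylidene-3-(3-methylbut-2-en-1-yl)-2H-pyran-4-olate | C=C1OC=CC(O[Li])=C1CC=C(C)C | intermediate
15 | 2-{(3R)-4-[3,4-bis(methoxymethoxy)-5-(3-methylbut-2-en-1-yl)phenyl]-3-[(tert-butyldimethylsilyl)oxy]-2-oxobutyl}-3-(3-methylbut-2-en-1-yl)-4H-pyran-4-one (formed as its enolate) | CC(C)=CCC1=C(CC(=O)[C@H](O[Si](C)(C)C(C)(C)C)Cc2cc(CC=C(C)C)c(OCOC)c(OCOC)c2)OC=CC1=O | intermediate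
16 | (8R)-9-[3,4-bis(methoxymethoxy)-5-(3-methylbut-2-en-1-yl)phenyl]-8-[(tert-butyldimethylsilyl)oxy]-1-methoxy-4-(3-methylbut-2-en-1-yl)non-1-ene-3,5,7-trione (drawn as the triketone; enol ether geometry and C4 not defined, present as enolates) | COC=CC(=O)C(CC=C(C)C)C(=O)CC(=O)[C@H](O[Si](C)(C)C(C)(C)C)Cc1cc(CC=C(C)C)c(OCOC)c(OCOC)c1 | intermediate
17 | (2R)-3-[3,4-bis(methoxymethoxy)-5-(3-methylbut-2-en-1-yl)phenyl]-2-[(tert-butyldimethylsilyl)oxy]-1-[2,4-dihydroxy-3-(3-methylbut-2-en-1-yl)phenyl]propan-1-one | CC(C)=CCc1c(O)ccc(C(=O)[C@H](O[Si](C)(C)C(C)(C)C)Cc2cc(CC=C(C)C)c(OCOC)c(OCOC)c2)c1O | intermediate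
18 | (2R)-1-[2,4-dihydroxy-3-(3-methylbut-2-en-1-yl)phenyl]-3-[3,4-dihydroxy-5-(3-methylbut-2-en-1-yl)phenyl]-2-hydroxypropan-1-one (CNP0286988.1) | CC(C)=CCc1cc(C[C@@H](O)C(=O)c2ccc(O)c(CC=C(C)C)c2O)cc(O)c1O | target

**Step count**
Total: 9 steps. Longest linear sequence: 7 steps (1, 2, 3, 4, 5, 8, 9); the pyranone arm (steps 6, 7) joins at step 8.

**Steps most likely to fail**

Step 8 (Proposed new method). Three processes may intervene: conjugate self-addition of the dienolate to neutral pyranone at C6, retro-Claisen cleavage of the triketone by methoxide instead of ring closure, and slow base-mediated epimerisation of the α-silyloxy ketone on prolonged heating. The fallback uses known chemistry, sets out from 10 and comes back to the route at 18. Ester 10 is converted with MeNH(OMe)·HCl and i-PrMgCl (THF, −20 °C) into (2R)-3-[3,4-bis(methoxymethoxy)-5-(3-methylbut-2-en-1-yl)phenyl]-2-[(tert-butyldimethylsilyl)oxy]-N-methoxy-N-methylpropanamide F1. Separately, commercial 4-bromoresorcinol is protected (MOMCl, i-Pr2NEt) as 1-bromo-2,4-bis(methoxymethoxy)benzene F2. F2 is deprotonated between its two acetal oxygens with LDA (THF, −78 °C) to [3-bromo-2,6-bis(methoxymethoxy)phenyl]lithium F3, and this is prenylated (CuI cat., prenyl bromide) to 1-bromo-2,4-bis(methoxymethoxy)-3-(3-methylbut-2-en-1-yl)benzene F4. Bromine–lithium exchange (n-BuLi, THF, −78 °C) gives [2,4-bis(methoxymethoxy)-3-(3-methylbut-2-en-1-yl)phenyl]lithium F5, which should add once to F1 through the chelated tetrahedral intermediate to give (2R)-1-[2,4-bis(methoxymethoxy)-3-(3-methylbut-2-en-1-yl)phenyl]-3-[3,4-bis(methoxymethoxy)-5-(3-methylbut-2-en-1-yl)phenyl]-2-[(tert-butyldimethylsilyl)oxy]propan-1-one F6. The acidic methanolysis of step 9, applied to F6, removes four MOM groups and the TBS group and should give 18.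

Step 9. Acid-catalysed addition of the free ortho-phenols to the prenyl double bonds (chroman formation) and acid-mediated enediol isomerisation of the α-ketol may compete with acetal cleavage. The fallback replaces the single Brønsted-acid solvolysis by a buffered silyl-transfer acetal cleavage followed by fluoride; it sets out from 17 and comes back at 18. Treatment of 17 with TMSOTf and 2,2′-bipyridyl (CH2Cl2, 0 °C → rt) should exchange the two aryl MOM acetals for silyl ethers and silylate the two free phenols, giving (2R)-2-[(tert-butyldimethylsilyl)oxy]-1-[3-(3-methylbut-2-en-1-yl)-2,4-bis(trimethylsilyloxy)phenyl]-3-[3-(3-methylbut-2-en-1-yl)-4,5-bis(trimethylsilyloxy)phenyl]propan-1-one F7. Aqueous work-up hydrolyses the aryl silyl ethers to (2R)-2-[(tert-butyldimethylsilyl)oxy]-1-[2,4-dihydroxy-3-(3-methylbut-2-en-1-yl)phenyl]-3-[3,4-dihydroxy-5-(3-methylbut-2-en-1-yl)phenyl]propan-1-one F8. HF·pyridine (THF/pyridine, 0 °C) then removes the TBS group and should give 18.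

Step 7. Allylic transposition during transmetalation and reductive elimination (γ-coupling to the 1,1-dimethylallyl isomer) and sluggish coupling of the pyranone triflate may erode the step. The fallback separates C–C coupling from construction of the trisubstituted alkene; it sets out from 12 and comes back at 13. Stille coupling of 12 with allyltributylstannane (Pd(PPh3)4, LiCl, DMF), where both allyl termini are equivalent, should give 2-methyl-3-(prop-2-en-1-yl)-4H-pyran-4-one F9. Cross-metathesis of F9 with 2-methylbut-2-ene (second-generation Ru–NHC benzylidene catalyst, CH2Cl2, 40 °C) then converts the allyl into the prenyl group and should give 13.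

**Further compounds**
F1 | step 8 | (2R)-3-[3,4-bis(methoxymethoxy)-5-(3-methylbut-2-en-1-yl)phenyl]-2-[(tert-butyldimethylsilyl)oxy]-N-methoxy-N-methylpropanamide | CON(C)C(=O)[C@H](O[Si](C)(C)C(C)(C)C)Cc1cc(CC=C(C)C)c(OCOC)c(OCOC)c1
F2 | step 8 | 1-bromo-2,4-bis(methoxymethoxy)benzene | COCOc1ccc(Br)c(OCOC)c1
F3 | step 8 | [3-bromo-2,6-bis(methoxymethoxy)phenyl]lithium | [Li]c1c(OCOC)ccc(Br)c1OCOC
F4 | step 8 | 1-bromo-2,4-bis(methoxymethoxy)-3-(3-methylbut-2-en-1-yl)benzene | CC(C)=CCc1c(OCOC)ccc(Br)c1OCOC
F5 | step 8 | [2,4-bis(methoxymethoxy)-3-(3-methylbut-2-en-1-yl)phenyl]lithium | [Li]c1ccc(OCOC)c(CC=C(C)C)c1OCOC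
F6 | step 8 | (2R)-1-[2,4-bis(methoxymethoxy)-3-(3-methylbut-2-en-1-yl)phenyl]-3-[3,4-bis(methoxymethoxy)-5-(3-methylbut-2-en-1-yl)phenyl]-2-[(tert-butyldimethylsilyl)oxy]propan-1-one | CC(C)=CCc1c(OCOC)ccc(C(=O)[C@H](O[Si](C)(C)C(C)(C)C)Cc2cc(CC=C(C)C)c(OCOC)c(OCOC)c2)c1OCOC
F7 | step 9 | (2R)-2-[(tert-butyldimethylsilyl)oxy]-1-[3-(3-methylbut-2-en-1-yl)-2,4-bis(trimethylsilyloxy)phenyl]-3-[3-(3-methylbut-2-en-1-yl)-4,5-bis(trimethylsilyloxy)phenyl]propan-1-one | CC(C)=CCc1c(O[Si](C)(C)C)ccc(C(=O)[C@H](O[Si](C)(C)C(C)(C)C)Cc2cc(CC=C(C)C)c(O[Si](C)(C)C)c(O[Si](C)(C)C)c2)c1O[Si](C)(C)C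
F8 | step 9 | (2R)-2-[(tert-butyldimethylsilyl)oxy]-1-[2,4-dihydroxy-3-(3-methylbut-2-en-1-yl)phenyl]-3-[3,4-dihydroxy-5-(3-methylbut-2-en-1-yl)phenyl]propan-1-one | CC(C)=CCc1c(O)ccc(C(=O)[C@H](O[Si](C)(C)C(C)(C)C)Cc2cc(CC=C(C)C)c(O)c(O)c2)c1O
F9 | step 7 | 2-methyl-3-(prop-2-en-1-yl)-4H-pyran-4-one | C=CCC1=C(C)OC=CC1=O
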